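**Retrosynthetic overview**

1. The strategy rests on ring A (C3a, C4, C5, C6, C7, C7a) of the trans-(2R,3R)-2,3-dihydrobenzofuran: it carries O1 at C7a and OMe at C6 (1,3-related), a carbon substituent at C5, and is fused to the dihydrofuran through C3a–C7a. This is the pattern left when a 6-alkoxy-4-methoxypyridazine with an acceptor at C3 adds an alkyne tethered through O1–C2–C3 and loses N2.
2. C5 (E)-propenyl ⇐ aldehyde (E-selective ethylidenation) ⇐ benzylic alcohol ⇐ methyl ester, the acceptor that activates the diazine.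
3. C3a–C7a and C4–C5 ⇐ intramolecular inverse-electron-demand Diels–Alder reaction of the alkyne-tethered pyridazine ester with loss of N2; ring A and the dihydrofuran ring form together in this one step, and no other ring is made.
4. Pyridazinyl ether ⇐ SNAr of the anti homopropargylic alkoxide on methyl 6-chloro-4-methoxypyridazine-3-carboxylate, which offers one chloride only (made from the 4,6-dichloro ester and NaOMe at C4).
5. C2 and C3 stereocentres ⇐ anti-selective propargylation of 3,4,5-trimethoxybenzaldehyde with the allenylzinc from (S)-but-3-yn-2-yl mesylate.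

Key step: step 5

Remark: a ring chloride is not used as the C3 acceptor, because in 3,6-dichloro-4-methoxypyridazine alkoxides are expected to displace the chloride next to the methoxy group (C6 is deactivated through the MeO–C4=C5–C6=N1 conjugation), which would put the tether on the wrong carbon; the ester leaves a single chloride and lowers the diazine LUMO.

**Route**

Step 1
Reactants: 1 (S)-but-3-yn-2-ol
Product: 2 (S)-but-3-yn-2-yl methanesulfonate
Conditions: MsCl (1.2 equiv), Et3N (1.5 equiv), CH2Cl2, −78 to 0 °C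
Reagents that add atoms: methanesulfonyl chloride, CS(=O)(=O)Cl
Why: Sulfonylation at oxygen (mesylation) leaves the C–O bond and hence the (S) centre untouched and installs the leaving group for the propargylation.

Step 2
Reactants: 2 (S)-but-3-yn-2-yl methanesulfonate; 3 3,4,5-trimethoxybenzaldehyde
Product: 5 (1R,2R)-2-methyl-1-(3,4,5-trimethoxyphenyl)but-3-yn-1-ol, via allenylzinc mesylate 4 (not isolated)
Conditions: Pd(OAc)2 (5 mol %), PPh3 (5 mol %), Et2Zn (3 equiv), THF, −78 to −20 °C; aq NH4Cl
Reagents that add atoms: none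
Why: Marshall propargylation: zerovalent palladium formed in situ displaces the mesylate anti (SN2′) to an allenylpalladium, transmetalation gives the configurationally defined (M)-allenylzinc 4, and its addition to the aldehyde through a cyclic SE2′ transition state with methyl anti to aryl should set the methyl-bearing centre as R (chirality transfer from the S mesylate) and the carbinol centre as R (anti relationship), the minor syn isomer being removed by chromatography.

Step 3
Reactants: 6 methyl 4,6-dichloropyridazine-3-carboxylate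
Product: 7 methyl 6-chloro-4-methoxypyridazine-3-carboxylate
Conditions: NaOMe (1.0 equiv), MeOH/THF, −20 to 0 °C
Reagents that add atoms: sodium methoxide, C[O-].[Na+]
Why: Nucleophilic aromatic substitution (SNAr): in 4,6-dichloropyridazine-3-carboxylates the C4 chloride, ortho to the ester and vinylogous to N1, is displaced first, so one equivalent of methoxide at low temperature should stop at the mono-methoxy chloride.

Step 4
Reactants: 5 (1R,2R)-2-methyl-1-(3,4,5-trimethoxyphenyl)but-3-yn-1-ol; 7 methyl 6-chloro-4-methoxypyridazine-3-carboxylate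
Product: 9 methyl 4-methoxy-6-{[(1R,2R)-2-methyl-1-(3,4,5-trimethoxyphenyl)but-3-yn-1-yl]oxy}pyridazine-3-carboxylate, via sodium alkoxide 8 (not isolated)
Conditions: NaH (1.05 equiv), THF, 0 °C; then 7 (1.1 equiv), THF, −20 to 20 °C
Reagents that add atoms: none
Why: SNAr of the sodium alkoxide at C6, the only carbon that still bears chloride and one activated by the adjacent ring nitrogen and the para ester, forms the aryl–O bond without touching the C–O stereocentre, so the tether oxygen can only end up on the carbon flanked by N1 and C5–H.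

Step 5
Reactants: 9 methyl 4-methoxy-6-{[(1R,2R)-2-methyl-1-(3,4,5-trimethoxyphenyl)but-3-yn-1-yl]oxy}pyridazine-3-carboxylate
Product: 11 methyl (2R,3R)-6-methoxy-3-methyl-2-(3,4,5-trimethoxyphenyl)-2,3-dihydro-1-benzofuran-5-carboxylate, via bicyclic azo adduct 10 (not isolated)
Conditions: 1,3,5-triisopropylbenzene (0.02 M), 180–200 °C, Ar
Reagents that add atoms: none
Why: Intramolecular inverse-electron-demand Diels–Alder reaction of an alkyne-tethered 1,2-diazine followed by retro-[4+2] loss of N2, the known thermal route from alkynyl pyridazines to indolines and 2,3-dihydrobenzofurans; the electron-poor diazine is the 4π unit across its C3 and C6 and the terminal alkyne the 2π unit. The internal alkyne carbon bonds to the alkoxy-bearing C6 (C3a–C7a) and the terminal carbon to the ester-bearing C3 (C4–C5) to give adduct 10, which expels N2 and delivers benzene ring A directly at the aromatic oxidation level. The dihydrofuran ring closes as the five-membered ring O1–C2–C3–C3a–C7a through the three-atom O–C–C tether, the only mode the tether allows, so the regiochemistry is fixed; ring A closes as the six-membered carbocycle made by the two new σ bonds and is kept after the cycloreversion. No stereocentre is formed: C2 and C3 are carried unchanged from 5 because no acid, base or metal is present, and the two bridgehead diastereomers of 10 converge on the same arene. The selectivity needed is cycloaddition ahead of thermal breakdown of the benzylic pyridazinyl ether; the ester on the diazine (lower LUMO) and the trans-disposed aryl and methyl groups on the tether (reactive rotamer) should secure it.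

Step 6
Reactants: 11 methyl (2R,3R)-6-methoxy-3-methyl-2-(3,4,5-trimethoxyphenyl)-2,3-dihydro-1-benzofuran-5-carboxylate
Product: 12 [(2R,3R)-6-methoxy-3-methyl-2-(3,4,5-trimethoxyphenyl)-2,3-dihydro-1-benzofuran-5-yl]methanol
Conditions: i-Bu2AlH (2.5 equiv), CH2Cl2, −78 to 0 °C; aq KNaC4H4O6
Reagents that add atoms: none
Why: Hydride reduction of the aryl ester to the benzylic alcohol; the aryl methyl ethers and the cyclic benzylic ether are inert to i-Bu2AlH at low temperature.

Step 7
Reactants: 12 [(2R,3R)-6-methoxy-3-methyl-2-(3,4,5-trimethoxyphenyl)-2,3-dihydro-1-benzofuran-5-yl]methanol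
Product: 13 (2R,3R)-6-methoxy-3-methyl-2-(3,4,5-trimethoxyphenyl)-2,3-dihydro-1-benzofuran-5-carbaldehyde
Conditions: MnO2 (15 equiv), CH2Cl2, 20 °C
Reagents that add atoms: none
Why: Chemoselective oxidation of the electron-rich benzylic alcohol on MnO2 stops at the aldehyde and uses no acid or base that could open or epimerise the dihydrofuran.

Step 8
Reactants: 13 (2R,3R)-6-methoxy-3-methyl-2-(3,4,5-trimethoxyphenyl)-2,3-dihydro-1-benzofuran-5-carbaldehyde
Product: 14 (2R,3R)-6-methoxy-3-methyl-5-[(E)-prop-1-en-1-yl]-2-(3,4,5-trimethoxyphenyl)-2,3-dihydro-1-benzofuran (target)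
Conditions: CrCl2 (8 equiv), CH3CHI2 (2 equiv), THF, 20 °C
Reagents that add atoms: 1,1-diiodoethane, CC(I)I
Why: Takai–Utimoto alkylidenation: the geminal dichromium reagent made from CH3CHI2 and CrCl2 adds to the aryl aldehyde and the β-oxido-chromium adduct eliminates from its less hindered rotamer, which should give the (E)-propenyl group with high selectivity under neutral conditions.

**Compound list**

1 | (S)-but-3-yn-2-ol | C#C[C@H](C)O | starting material
2 | (S)-but-3-yn-2-yl methanesulfonate | C#C[C@H](C)OS(C)(=O)=O | intermediate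
3 | 3,4,5-trimethoxybenzaldehyde | COc1cc(C=O)cc(OC)c1OC | starting material
4 | (M)-buta-1,2-dien-1-ylzinc methanesulfonate (axial configuration M, equal to aR) | CC=C=C[Zn]OS(C)(=O)=O | intermediate
5 | (1R,2R)-2-methyl-1-(3,4,5-trimethoxyphenyl)but-3-yn-1-ol (anti) | O[C@@H](c1cc(OC)c(OC)c(OC)c1)[C@@H](C#C)C | intermediate
6 | methyl 4,6-dichloropyridazine-3-carboxylate | COC(=O)c1nnc(Cl)cc1Cl | starting material
7 | methyl 6-chloro-4-methoxypyridazine-3-carboxylate | COC(=O)c1nnc(Cl)cc1OC | intermediate
8 | sodium (1R,2R)-2-methyl-1-(3,4,5-trimethoxyphenyl)but-3-yn-1-olate | [Na+].[O-][C@@H](c1cc(OC)c(OC)c(OC)c1)[C@@H](C#C)C | intermediate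
9 | methyl 4-methoxy-6-{[(1R,2R)-2-methyl-1-(3,4,5-trimethoxyphenyl)but-3-yn-1-yl]oxy}pyridazine-3-carboxylate | COC(=O)c1nnc(O[C@@H](c2cc(OC)c(OC)c(OC)c2)[C@@H](C#C)C)cc1OC | intermediate
10 | [4+2] adduct: 2,3-diazabicyclo[2.2.2]octa-2,5,7-triene with CO2Me on one bridgehead, the ether oxygen on the other, OMe on the C=C bridge next to the ester bridgehead, and the dihydrofuran fused across the oxygen-bearing bridgehead and the former internal alkyne carbon; either bridgehead diastereomer | COC(=O)C12N=NC3(C=C1OC)O[C@@H](c1cc(OC)c(OC)c(OC)c1)[C@H](C)C3=C2 | intermediate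
11 | methyl (2R,3R)-6-methoxy-3-methyl-2-(3,4,5-trimethoxyphenyl)-2,3-dihydro-1-benzofuran-5-carboxylate | COC(=O)c1cc2c(cc1OC)O[C@@H](c1cc(OC)c(OC)c(OC)c1)[C@@H]2C | intermediate
12 | [(2R,3R)-6-methoxy-3-methyl-2-(3,4,5-trimethoxyphenyl)-2,3-dihydro-1-benzofuran-5-yl]methanol | OCc1cc2c(cc1OC)O[C@@H](c1cc(OC)c(OC)c(OC)c1)[C@@H]2C | intermediate
13 | (2R,3R)-6-methoxy-3-methyl-2-(3,4,5-trimethoxyphenyl)-2,3-dihydro-1-benzofuran-5-carbaldehyde | O=Cc1cc2c(cc1OC)O[C@@H](c1cc(OC)c(OC)c(OC)c1)[C@@H]2C | intermediate
14 | (2R,3R)-6-methoxy-3-methyl-5-[(E)-prop-1-en-1-yl]-2-(3,4,5-trimethoxyphenyl)-2,3-dihydro-1-benzofuran | C/C=C/c1cc2c(cc1OC)O[C@@H](c1cc(OC)c(OC)c(OC)c1)[C@@H]2C | target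

**Step count**

Total steps: 8. Longest linear sequence: 7 (steps 1, 2, 4, 5, 6, 7, 8); step 3 is a one-step branch.

**Steps most likely to fail**

1. Step 5. The cycloaddition may lag behind thermal breakdown of the benzylic pyridazinyl ether (syn-elimination to the pyridazinone and an enyne, or O-to-N migration), because two alkoxy donors remain on the diazine. The fallback sets out from 3 and comes back at 14 without any diazine cycloaddition. Aldehyde 3 is ethylidenated (CrCl2, CH3CHI2, THF, 20 °C) to (E)-1,2,3-trimethoxy-5-(prop-1-en-1-yl)benzene F1. F1 and 2-methoxy-1,4-benzoquinone are combined under TiCl2(TADDOLate) (from TiCl4, Ti(Oi-Pr)4 and the TADDOL antipode that leads to the 2R,3R series; CH2Cl2, −78 °C) in the titanium-promoted quinone–styrene formal [3+2] cycloaddition; the methyl-bearing alkene carbon bonds to quinone C5 and the C4 oxygen closes on the benzylic carbon, which should give (2R,3R)-6-methoxy-3-methyl-2-(3,4,5-trimethoxyphenyl)-2,3-dihydro-1-benzofuran-5-ol F2 (trans), with 5-OH and 6-OMe in place; its enantiomeric purity may have to be raised by recrystallisation. Tf2O/pyridine (CH2Cl2, 0 °C) converts F2 into (2R,3R)-6-methoxy-3-methyl-2-(3,4,5-trimethoxyphenyl)-2,3-dihydro-1-benzofuran-5-yl trifluoromethanesulfonate F3, and Suzuki coupling of F3 with CH3CH=CHBF3K (Pd(OAc)2, SPhos, K3PO4, toluene/H2O, 80 °C) should give 14.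

2. Step 4. Acyl transfer from the methyl ester to the hindered alkoxide, or exchange at the C4 methoxy carbon, would each release methoxide that then consumes the C6 chloride. The fallback sets out from 7 (with 5) and comes back at 9, with the ester masked as a carboxylate that cannot be acylated. Ester 7 is saponified (LiOH, 1.05 equiv, THF/H2O, 0 °C) to lithium 6-chloro-4-methoxypyridazine-3-carboxylate F4. SNAr of F4 with alkoxide 8 (from 5 and NaH; DMF, 50–60 °C) and buffered acidification (aq NaH2PO4) should give 4-methoxy-6-{[(1R,2R)-2-methyl-1-(3,4,5-trimethoxyphenyl)but-3-yn-1-yl]oxy}pyridazine-3-carboxylic acid F5. O-Methylation of F5 (MeI, K2CO3, DMF, 20 °C) returns 9.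

3. Step 2. Anti/syn discrimination may be incomplete with the aromatic aldehyde, and the allenylpalladium may partly racemise before transmetalation. The fallback sets out from 3 and comes back at 5 by crotylboration and alkene-to-alkyne conversion. Brown crotylboration of 3 with (E)-crotyldiisopinocampheylborane (from trans-2-butene, n-BuLi/KOt-Bu, (+)-Ipc2BOMe and BF3·OEt2, THF, −78 °C; NaOH/H2O2 work-up; the antipode is chosen so that the Re face of the aldehyde is attacked) should give (1R,2R)-2-methyl-1-(3,4,5-trimethoxyphenyl)but-3-en-1-ol F6. Silylation (TBSOTf, 2,6-lutidine, CH2Cl2, 0 °C) gives tert-butyldimethylsilyl ether F7. Oxidative cleavage of the vinyl group (OsO4 cat., NaIO4, 2,6-lutidine, dioxane/H2O) gives (2S,3R)-3-[(tert-butyldimethylsilyl)oxy]-2-methyl-3-(3,4,5-trimethoxyphenyl)propanal F8. Ohira–Bestmann homologation (dimethyl (1-diazo-2-oxopropyl)phosphonate, K2CO3, MeOH, 0 to 20 °C) gives silyl-protected alkyne F9, and Bu4NF (THF, 0 °C) releases 5.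

**Further compounds**

F1 | step 5 | (E)-1,2,3-trimethoxy-5-(prop-1-en-1-yl)benzene | C/C=C/c1cc(OC)c(OC)c(OC)c1
F2 | step 5 | (2R,3R)-6-methoxy-3-methyl-2-(3,4,5-trimethoxyphenyl)-2,3-dihydro-1-benzofuran-5-ol | Oc1cc2c(cc1OC)O[C@@H](c1cc(OC)c(OC)c(OC)c1)[C@@H]2C
F3 | step 5 | (2R,3R)-6-methoxy-3-methyl-2-(3,4,5-trimethoxyphenyl)-2,3-dihydro-1-benzofuran-5-yl trifluoromethanesulfonate | O=S(=O)(Oc1cc2c(cc1OC)O[C@@H](c1cc(OC)c(OC)c(OC)c1)[C@@H]2C)C(F)(F)F
F4 | step 4 | lithium 6-chloro-4-methoxypyridazine-3-carboxylate | [Li+].[O-]C(=O)c1nnc(Cl)cc1OC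
F5 | step 4 | 4-methoxy-6-{[(1R,2R)-2-methyl-1-(3,4,5-trimethoxyphenyl)but-3-yn-1-yl]oxy}pyridazine-3-carboxylic acid | OC(=O)c1nnc(O[C@@H](c2cc(OC)c(OC)c(OC)c2)[C@@H](C#C)C)cc1OC
F6 | step 2 | (1R,2R)-2-methyl-1-(3,4,5-trimethoxyphenyl)but-3-en-1-ol | O[C@@H](c1cc(OC)c(OC)c(OC)c1)[C@@H](C=C)C
F7 | step 2 | tert-butyldimethyl{[(1R,2R)-2-methyl-1-(3,4,5-trimethoxyphenyl)but-3-en-1-yl]oxy}silane | CC(C)(C)[Si](C)(C)O[C@@H](c1cc(OC)c(OC)c(OC)c1)[C@@H](C=C)C
F8 | step 2 | (2S,3R)-3-[(tert-butyldimethylsilyl)oxy]-2-methyl-3-(3,4,5-trimethoxyphenyl)propanal | CC(C)(C)[Si](C)(C)O[C@@H](c1cc(OC)c(OC)c(OC)c1)[C@@H](C=O)C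
F9 | step 2 | tert-butyldimethyl{[(1R,2R)-2-methyl-1-(3,4,5-trimethoxyphenyl)but-3-yn-1-yl]oxy}silane | CC(C)(C)[Si](C)(C)O[C@@H](c1cc(OC)c(OC)c(OC)c1)[C@@H](C#C)C
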